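**Plan**
1. Retrosynthesis first removes two aryl silyl ethers, then cuts both C(=O)–C(alkene) bonds of the quinone ring (C1–C2 and C3–C4, naphthoquinone numbering) in one operation. This gives a 3,6-dioxygenated phthaloyl unit (as its cobaltacycle, from a benzocyclobutenedione) and a terminal alkyne that already carries the stereocentre and the complete ester side chain.
2. The feature that allows this: the carbonyl carbons C1 and C4 both sit on the benzo ring (C8a, C4a), whose C5 and C8 oxygens are identical, so the two acyl termini are equivalent and no regiochemistry arises. C3 carries only H (so a terminal alkyne fits), and the stereocentre is exocyclic on C2.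
3. The alkyne is cut at the ester C–O bond (3-acetoxy-3-methylbutanoic acid plus an (R)-propargylic alcohol). The alcohol goes back to 3-(trimethylsilyl)propynal, an allyl group and an isopropylidene unit (cross-metathesis).
4. Forward ring order: the benzo ring is bought; the four-membered ring comes from an aryne [2+2] cycloaddition and is oxidised to the 1,2-dione; methyl ethers are exchanged for silyl ethers; cobalt inserts to the five-membered metallacycle; the quinone ring is formed last, then desilylation.
5. Stereochemistry: the single (R) centre is set by reagent-controlled Brown allylboration and is carried through unchanged, since no later step makes or breaks a bond at it.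

Key step: step 11

Remark: the stereocentre written in the target SMILES is (R) (the shikonin series), and the route is built for that enantiomer. (+)-Ipc2B(allyl), CoCl(PPh3)3 and 1,1-diethoxyethene are taken as purchasable.

**Step 1**
Reactants: 1 3-(trimethylsilyl)prop-2-ynal
Product: 2 (R)-1-(trimethylsilyl)hex-5-en-1-yn-3-ol
Conditions: (+)-Ipc2B(allyl) (1.2 equiv, 1 M in pentane), Et2O, −100 → −78 °C; then MeOH, pH 7 phosphate buffer, 30% H2O2, 0 °C → rt
Reagents that add atoms: (+)-B-allyldiisopinocampheylborane (the enantiomer made from (−)-α-pinene) C=CCB([C@H]1C[C@H]2C[C@@H]([C@@H]1C)C2(C)C)[C@H]1C[C@H]2C[C@@H]([C@@H]1C)C2(C)C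
Why: Brown asymmetric allylboration through a closed chair transition state with the alkynyl group equatorial; the two isopinocampheyl groups of the (−)-α-pinene-derived reagent should direct the allyl group to the Re face of the aldehyde and so set the (R) carbinol centre by reagent control.

**Step 2**
Reactants: 2 (R)-1-(trimethylsilyl)hex-5-en-1-yn-3-ol
Product: 3 (R)-6-methyl-1-(trimethylsilyl)hept-5-en-1-yn-3-ol
Conditions: second-generation Grubbs catalyst RuCl2(=CHPh)(H2IMes)(PCy3) (5 mol %), 2-methyl-2-butene (large excess)/CH2Cl2, 40 °C, sealed vessel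
Reagents that add atoms: 2-methyl-2-butene CC=C(C)C
Why: olefin cross-metathesis of a terminal alkene with 2-methyl-2-butene is a standard way to install the prenyl-type trisubstituted alkene; the silyl-capped internal alkyne is too hindered for enyne metathesis and the carbinol centre is not involved.

**Step 3**
Reactants: 3 (R)-6-methyl-1-(trimethylsilyl)hept-5-en-1-yn-3-ol
Product: 4 (R)-6-methylhept-5-en-1-yn-3-ol
Conditions: K2CO3 (0.2 equiv), MeOH, 0 °C → rt
Reagents that add atoms: none
Why: carbonate-catalysed methanolysis of the alkynyl C–Si bond (protodesilylation) is routine and leaves the secondary alcohol and the trisubstituted alkene untouched.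

**Step 4**
Reactants: 5 3-hydroxy-3-methylbutanoic acid
Product: 7 3-acetoxy-3-methylbutanoic acid, via acetic 3-acetoxy-3-methylbutanoic anhydride 6 (not isolated)
Conditions: AcCl (excess, neat), 0 °C → rt; then THF/H2O, rt
Reagents that add atoms: acetyl chloride CC(=O)Cl
Why: O-acetylation of a tertiary alcohol by neat acetyl chloride runs without base, so β-elimination has no promoter, and the mixed anhydride formed at the carboxyl group is hydrolysed back to the acid on aqueous work-up.

**Step 5**
Reactants: 4 (R)-6-methylhept-5-en-1-yn-3-ol; 7 3-acetoxy-3-methylbutanoic acid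
Product: 8 (3R)-6-methylhept-5-en-1-yn-3-yl 3-acetoxy-3-methylbutanoate
Conditions: DCC (1.2 equiv), DMAP (0.1 equiv), CH2Cl2, 0 °C → rt
Reagents that add atoms: none
Why: Steglich esterification (carbodiimide activation, DMAP acyl transfer) acylates the secondary propargylic alcohol with retention because no bond at the stereocentre is broken, and low temperature with only catalytic DMAP should hold back β-elimination of acetate.

**Step 6**
Reactants: 9 2-bromo-1,4-dimethoxybenzene; 10 1,1-diethoxyethene
Product: 13 3,6-dimethoxybenzocyclobutenone (2,5-dimethoxybicyclo[4.2.0]octa-1,3,5-trien-7-one), via 3,6-dimethoxybenzyne 11 (not isolated), via diethyl ketal 12 (not isolated)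
Conditions: NaNH2 (2.5 equiv), THF, reflux; then 1 M aq. HCl, THF, rt
Reagents that add atoms: water O (ketone oxygen of 13)
Why: aryne [2+2] cycloaddition, in which the amide base converts 9 into the symmetric 3,6-dimethoxybenzyne that adds the electron-rich ketene acetal (only one regioisomer is possible), and dilute acid then hydrolyses the ketal to the benzocyclobutenone.

**Step 7**
Reactants: 13 3,6-dimethoxybenzocyclobutenone
Product: 15 3,6-dimethoxybenzocyclobutene-1,2-dione, via 8,8-dibromo ketone 14 (not isolated)
Conditions: NBS (2.2 equiv), (PhCO2)2 (cat.), PhCF3, reflux; then 50% aq. H2SO4, 55 °C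
Reagents that add atoms: N-bromosuccinimide O=C1CCC(=O)N1Br (bromine atoms of 14); water O (new carbonyl oxygen of 15)
Why: radical (Wohl–Ziegler) gem-dibromination of the benzylic CH2 next to the ketone followed by hydrolysis of the gem-dibromide is the established way from benzocyclobutenones to benzocyclobutenediones, which cannot be oxidised through the antiaromatic enol.

**Step 8**
Reactants: 15 3,6-dimethoxybenzocyclobutene-1,2-dione
Product: 16 3,6-dihydroxybenzocyclobutene-1,2-dione
Conditions: BBr3 (3 equiv), CH2Cl2, −78 → 0 °C; then H2O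
Reagents that add atoms: none
Why: Lewis-acid ether cleavage, in which bromide attacks the O-methyl carbon of the boron-complexed aryl ether (SN2), removes both methyl groups at low temperature where the strained dione ring should stay intact.

**Step 9**
Reactants: 16 3,6-dihydroxybenzocyclobutene-1,2-dione
Product: 17 3,6-bis(tert-butyldimethylsilyloxy)benzocyclobutene-1,2-dione
Conditions: TBSOTf (2.4 equiv), 2,6-lutidine (3 equiv), CH2Cl2, −78 → 0 °C
Reagents that add atoms: tert-butyldimethylsilyl trifluoromethanesulfonate CC(C)(C)[Si](C)(C)OS(=O)(=O)C(F)(F)F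
Why: phenol silylation with a silyl triflate and a hindered non-nucleophilic base avoids nucleophilic opening of the strained dione and installs groups that fluoride removes at the end under near-neutral conditions.

**Step 10**
Reactants: 17 3,6-bis(tert-butyldimethylsilyloxy)benzocyclobutene-1,2-dione
Product: 19 chloro(dimethylglyoxime-N,N')(pyridine)[3,6-bis(tert-butyldimethylsilyloxy)phthaloyl]cobalt (trivalent cobalt), via bis(triphenylphosphine) phthaloylcobalt chloride 18 (not isolated)
Conditions: CoCl(PPh3)3 (1.05 equiv), PhCl, 50 °C, Ar; then dimethylglyoxime (1.1 equiv), pyridine, rt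
Reagents that add atoms: chlorotris(triphenylphosphine)cobalt (monovalent cobalt) Cl[Co-3]([P+](c1ccccc1)(c1ccccc1)c1ccccc1)([P+](c1ccccc1)(c1ccccc1)c1ccccc1)[P+](c1ccccc1)(c1ccccc1)c1ccccc1; dimethylglyoxime CC(=NO)C(C)=NO; pyridine c1ccncc1
Why: oxidative addition of the strained C(=O)–C(=O) bond of a benzocyclobutenedione to monovalent cobalt gives the five-membered phthaloylcobalt metallacycle, and ligand exchange of the two phosphines for dimethylglyoxime and pyridine gives the air-stable complex that is known to react with alkynes.

**Step 11**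
Reactants: 19 chloro(dimethylglyoxime-N,N')(pyridine)[3,6-bis(tert-butyldimethylsilyloxy)phthaloyl]cobalt; 8 (3R)-6-methylhept-5-en-1-yn-3-yl 3-acetoxy-3-methylbutanoate
Product: 20 (1R)-1-[5,8-bis(tert-butyldimethylsilyloxy)-1,4-dioxo-1,4-dihydronaphthalen-2-yl]-4-methylpent-3-en-1-yl 3-acetoxy-3-methylbutanoate
Conditions: 19 (1.2 equiv), CoCl2·6H2O (1 equiv), ClCH2CH2Cl, 80 °C, sealed tube, Ar
Reagents that add atoms: none
Why: CoCl2·6H2O acts as a Lewis acid that labilises a ligand on the coordinatively saturated trivalent cobalt of 19; the terminal alkyne of 8 then binds and inserts into one cobalt–acyl bond (first C–C bond), and acyl–alkenyl reductive elimination at cobalt makes the second C–C bond and releases the quinone and monovalent cobalt. The closest known reaction type is the phthaloylcobalt–alkyne naphthoquinone synthesis (Liebeskind quinone synthesis), here applied to a new phthaloyl complex and a new alkyne. The six-membered quinone ring (C1, C2, C3, C4, C4a, C8a) closes in the reductive elimination, that is by a metal-mediated formal [4+2] annulation of the four-carbon phthaloyl unit with the two alkyne carbons and not by a polar cyclisation. No stereocentre is created; the (R) centre lies outside the reacting atoms, no bond to it is made or broken, and it should therefore arrive unchanged. Regioselectivity is not needed because the two acyl carbons of the 3,6-disubstituted phthaloyl unit are equivalent, so either insertion orientation gives the same 2-substituted quinone; chemoselectivity for the alkyne over the trisubstituted alkene follows from the much stronger binding and faster insertion of an alkyne at cobalt. The near-neutral medium should spare both esters, and partial loss of an aryl silyl group would be harmless because step 12 removes both.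

**Step 12**
Reactants: 20 (1R)-1-[5,8-bis(tert-butyldimethylsilyloxy)-1,4-dioxo-1,4-dihydronaphthalen-2-yl]-4-methylpent-3-en-1-yl 3-acetoxy-3-methylbutanoate
Product: 21 (1R)-1-(5,8-dihydroxy-1,4-dioxo-1,4-dihydronaphthalen-2-yl)-4-methylpent-3-en-1-yl 3-acetoxy-3-methylbutanoate (the target)
Conditions: Bu4NF (2.2 equiv), AcOH (2.5 equiv), THF, 0 °C
Reagents that add atoms: none
Why: fluoride-mediated cleavage of aryl silyl ethers should be fast at 0 °C because the phenoxides peri to the quinone carbonyls are very good leaving groups, and the acetic acid buffer keeps the medium near neutral so that neither ester is cleaved nor acetate eliminated.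

**Compound list**
1 | 3-(trimethylsilyl)prop-2-ynal | C[Si](C)(C)C#CC=O | starting material
2 | (R)-1-(trimethylsilyl)hex-5-en-1-yn-3-ol | O[C@H](CC=C)C#C[Si](C)(C)C | intermediate
3 | (R)-6-methyl-1-(trimethylsilyl)hept-5-en-1-yn-3-ol | O[C@H](CC=C(C)C)C#C[Si](C)(C)C | intermediate
4 | (R)-6-methylhept-5-en-1-yn-3-ol | O[C@H](CC=C(C)C)C#C | intermediate
5 | 3-hydroxy-3-methylbutanoic acid | CC(C)(O)CC(=O)O | starting material
6 | acetic 3-acetoxy-3-methylbutanoic anhydride (not isolated) | CC(=O)OC(C)(C)CC(=O)OC(C)=O | intermediate
7 | 3-acetoxy-3-methylbutanoic acid | CC(=O)OC(C)(C)CC(=O)O | intermediate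
8 | (3R)-6-methylhept-5-en-1-yn-3-yl 3-acetoxy-3-methylbutanoate | CC(=O)OC(C)(C)CC(=O)O[C@H](CC=C(C)C)C#C | intermediate
9 | 2-bromo-1,4-dimethoxybenzene | COc1ccc(OC)c(Br)c1 | starting material
10 | 1,1-diethoxyethene | C=C(OCC)OCC | starting material
11 | 3,6-dimethoxybenzyne (not isolated) | COC1=CC=C(OC)C#C1 | intermediate
12 | 7,7-diethoxy-2,5-dimethoxybicyclo[4.2.0]octa-1,3,5-triene (diethyl ketal, not isolated) | COc1ccc(OC)c2c1CC2(OCC)OCC | intermediate
13 | 3,6-dimethoxybenzocyclobutenone (2,5-dimethoxybicyclo[4.2.0]octa-1,3,5-trien-7-one) | COc1ccc(OC)c2c1CC2=O | intermediate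
14 | 8,8-dibromo-2,5-dimethoxybicyclo[4.2.0]octa-1,3,5-trien-7-one (not isolated) | COc1ccc(OC)c2c1C(Br)(Br)C2=O | intermediate
15 | 3,6-dimethoxybenzocyclobutene-1,2-dione | COc1ccc(OC)c2c1C(=O)C2=O | intermediate
16 | 3,6-dihydroxybenzocyclobutene-1,2-dione | Oc1ccc(O)c2c1C(=O)C2=O | intermediate
17 | 3,6-bis(tert-butyldimethylsilyloxy)benzocyclobutene-1,2-dione | CC(C)(C)[Si](C)(C)Oc1ccc(O[Si](C)(C)C(C)(C)C)c2c1C(=O)C2=O | intermediate
18 | chloro[3,6-bis(tert-butyldimethylsilyloxy)phthaloyl]bis(triphenylphosphine)cobalt, trivalent cobalt (not isolated) | O=C1c2c(O[Si](C)(C)C(C)(C)C)ccc(O[Si](C)(C)C(C)(C)C)c2C(=O)[Co-2]1(Cl)([P+](c1ccccc1)(c1ccccc1)c1ccccc1)[P+](c1ccccc1)(c1ccccc1)c1ccccc1 | intermediate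
19 | chloro(dimethylglyoxime-N,N')(pyridine)[3,6-bis(tert-butyldimethylsilyloxy)phthaloyl]cobalt, trivalent cobalt | CC1=[N+](O)[Co-3]2(Cl)([n+]3ccccc3)(C(=O)c3c(O[Si](C)(C)C(C)(C)C)ccc(O[Si](C)(C)C(C)(C)C)c3C2=O)[N+](O)=C1C | intermediate
20 | (1R)-1-[5,8-bis(tert-butyldimethylsilyloxy)-1,4-dioxo-1,4-dihydronaphthalen-2-yl]-4-methylpent-3-en-1-yl 3-acetoxy-3-methylbutanoate | CC(=O)OC(C)(C)CC(=O)O[C@H](CC=C(C)C)C1=CC(=O)c2c(O[Si](C)(C)C(C)(C)C)ccc(O[Si](C)(C)C(C)(C)C)c2C1=O | intermediate
21 | (1R)-1-(5,8-dihydroxy-1,4-dioxo-1,4-dihydronaphthalen-2-yl)-4-methylpent-3-en-1-yl 3-acetoxy-3-methylbutanoate | CC(=O)OC(C)(C)CC(=O)O[C@H](CC=C(C)C)C1=CC(=O)c2c(O)ccc(O)c2C1=O | target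

**Count**
Total steps: 12. Longest linear sequence: 7 steps (steps 6 to 12, from 9 and 10 to 21); the alkyne arm (steps 1, 2, 3, 5) and the acid (step 4) join it at step 11.

**Steps most likely to fail**

Step 11. What may go wrong: alkyne uptake at the cobalt centre, flanked by two bulky silyloxy groups, may be slow, so that cobalt-mediated oligomerisation of the terminal alkyne or Lewis-acid ionisation of the propargylic ester overtakes the annulation. The fallback sets out from 4 and 17 and comes back to the route at 21; it forms the same two ring bonds in two separate thermal steps without a metal.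
- Alkynol 4 would be silylated (TBSCl, imidazole, DMF) to (R)-3-(tert-butyldimethylsilyloxy)-6-methylhept-5-en-1-yne F1.
- Its lithium acetylide (n-BuLi, THF, −78 °C) would be added to one carbonyl group of 17 to give the 8-alkynyl-8-hydroxybenzocyclobutenone F2, as a mixture of epimers at the new carbinol carbon, which is lost in the next step.
- Thermolysis (p-xylene, 130 °C) should open the four-membered ring to the o-quinoid vinylketene, which closes onto the alkyne and takes up the hydroxyl hydrogen to give tris-silylated shikonin F3 (Moore-type ring expansion of a 4-alkynyl-4-hydroxycyclobutenone to a quinone; an alkyl-substituted alkyne favours the six-membered ring).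
- Bu4NF/AcOH (THF, 0 °C → rt) would remove all three silyl groups to give shikonin F4.
- Steglich esterification of shikonin F4 with 7 (DCC, DMAP cat., CH2Cl2, 0 °C) should take place at the side-chain hydroxyl, since the two peri phenols are locked in hydrogen bonds to the quinone carbonyls, and would give 21.

Step 7. What may go wrong: electrophilic bromination of the electron-rich dimethoxy-substituted ring may compete with the radical gem-dibromination, and the dibromide may hydrolyse incompletely. The fallback sets out from 13 and comes back to the route at 16; it moves the protecting-group exchange ahead of the oxidation and so also takes the Lewis-acid demethylation of step 8 away from the strained dione.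
- Ketone 13 would be demethylated (BBr3, CH2Cl2, −78 → 0 °C) to 3,6-dihydroxybenzocyclobutenone F5.
- Acetylation (Ac2O, pyridine, rt) would give 3,6-diacetoxybenzocyclobutenone F6, whose acyloxy-deactivated ring no longer competes for bromine.
- Radical dibromination (NBS, (PhCO2)2 cat., PhCF3, reflux) would give 8,8-dibromo-3,6-diacetoxybenzocyclobutenone F7.
- Hydrolysis (50% aq. H2SO4, 55 °C) would cleave the gem-dibromide and both aryl acetates and give 16 directly.

Step 5. What may go wrong: base-promoted β-elimination of acetate from the activated acyl donor would lead to the 3-methylbut-2-enoate ester, and rearrangement of the activated acid to an N-acylurea would consume it. The fallback sets out from 4 and comes back to the route at 8; it builds the acyl chain on the ester by C–C bond formation instead of acylating with the preformed acid.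
- Alcohol 4 would be acylated with bromoacetyl bromide (pyridine, CH2Cl2, 0 °C) to (3R)-6-methylhept-5-en-1-yn-3-yl bromoacetate F8.
- A Reformatsky reaction with acetone (activated zinc dust, THF, reflux) would give (3R)-6-methylhept-5-en-1-yn-3-yl 3-hydroxy-3-methylbutanoate F9; the zinc enolate is not basic enough to deprotonate the terminal alkyne.
- Acetylation of the tertiary alcohol (Ac2O, DMAP cat., Et3N, CH2Cl2, rt) would give 8.

**Further compounds**
F1 | step 11 | (R)-3-(tert-butyldimethylsilyloxy)-6-methylhept-5-en-1-yne | CC(C)(C)[Si](C)(C)O[C@H](CC=C(C)C)C#C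
F2 | step 11 | 8-hydroxy-8-[(3R)-3-(tert-butyldimethylsilyloxy)-6-methylhept-5-en-1-yn-1-yl]-2,5-bis(tert-butyldimethylsilyloxy)bicyclo[4.2.0]octa-1,3,5-trien-7-one | CC(C)(C)[Si](C)(C)O[C@H](CC=C(C)C)C#CC1(O)C(=O)c2c(O[Si](C)(C)C(C)(C)C)ccc(O[Si](C)(C)C(C)(C)C)c21
F3 | step 11 | 5,8-bis(tert-butyldimethylsilyloxy)-2-[(1R)-1-(tert-butyldimethylsilyloxy)-4-methylpent-3-en-1-yl]naphthalene-1,4-dione | CC(C)(C)[Si](C)(C)O[C@H](CC=C(C)C)C1=CC(=O)c2c(O[Si](C)(C)C(C)(C)C)ccc(O[Si](C)(C)C(C)(C)C)c2C1=O
F4 | step 11 | shikonin, 5,8-dihydroxy-2-[(1R)-1-hydroxy-4-methylpent-3-en-1-yl]naphthalene-1,4-dione | O[C@H](CC=C(C)C)C1=CC(=O)c2c(O)ccc(O)c2C1=O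
F5 | step 7 | 3,6-dihydroxybenzocyclobutenone | Oc1ccc(O)c2c1CC2=O
F6 | step 7 | 3,6-diacetoxybenzocyclobutenone | CC(=O)Oc1ccc(OC(C)=O)c2c1CC2=O
F7 | step 7 | 8,8-dibromo-3,6-diacetoxybenzocyclobutenone | CC(=O)Oc1ccc(OC(C)=O)c2c1C(Br)(Br)C2=O
F8 | step 5 | (3R)-6-methylhept-5-en-1-yn-3-yl bromoacetate | BrCC(=O)O[C@H](CC=C(C)C)C#C
F9 | step 5 | (3R)-6-methylhept-5-en-1-yn-3-yl 3-hydroxy-3-methylbutanoate | CC(C)(O)CC(=O)O[C@H](CC=C(C)C)C#C
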